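**Retrosynthetic overview**
- Calyxin H ⇒ removal of two MOM groups ⇒ Claisen–Schmidt disconnection of the chalcone into a ring A acetophenone that already carries the whole diarylheptenyl chain, plus a protected 4-hydroxybenzaldehyde (ring B).
- The E-olefin of the heptenyl chain ⇒ cross-metathesis of a 3,3-diarylpropene with (S)-1-phenylhex-5-en-3-ol (carbinol centre from a Brown allylation of 3-phenylpropanal).
- The ring A–CH(aryl) bond and the bis-benzylic (S) centre ⇒ a new catalytic enantioselective aromatic Claisen rearrangement of the cinnamyl ether of the ring A phenol (ether from a Mitsunobu reaction with a p-coumaryl alcohol pivalate).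
- No ring is constructed: all three benzene rings are bought and joined in the order ring A + hydroxyphenyl ring, then the phenethyl carbinol chain, then ring B.

Assumption: 1, 3, 9 and 13 are taken as catalogue compounds, and the ligand antipode in step 5 is the one that gives the (S) centre as drawn; a test reaction on first use will show which antipode that is.

**Route**

Step 1
Reactants: 1 2',4'-dihydroxy-6'-methoxyacetophenone
Product: 2 1-[2-hydroxy-6-methoxy-4-(methoxymethoxy)phenyl]ethan-1-one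
Conditions: MOMCl (1.1 equiv), i-Pr2NEt (1.5 equiv), CH2Cl2, 0 °C to rt
Reagents that add atoms: chloromethyl methyl ether (MOMCl), COCCl
Why: O-alkylation (MOM protection) is selective because the 4'-OH para to the acetyl group is free and the more acidic one, whereas the 2'-OH is locked in a hydrogen bond to the ketone.

Step 2
Reactants: 3 methyl (E)-3-(4-hydroxyphenyl)prop-2-enoate (methyl p-coumarate)
Product: 4 4-[(E)-3-hydroxyprop-1-en-1-yl]phenol (p-coumaryl alcohol)
Conditions: i-Bu2AlH (3.5 equiv), THF, −78 to 0 °C; aq. potassium sodium tartrate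
Reagents that add atoms: none
Why: Hydride 1,2-reduction of the unsaturated ester by i-Bu2AlH gives the allylic alcohol without touching the E-olefin, the extra equivalent covering the phenol.

Step 3
Reactants: 4 4-[(E)-3-hydroxyprop-1-en-1-yl]phenol
Product: 5 4-[(E)-3-hydroxyprop-1-en-1-yl]phenyl pivalate
Conditions: PivCl (1.05 equiv), NaOH (1.05 equiv), THF/H2O, 0 °C
Reagents that add atoms: pivaloyl chloride, CC(C)(C)C(=O)Cl
Why: Schotten–Baumann acylation is chemoselective because one equivalent of hydroxide ionises only the phenol (pKa about 10), so the phenoxide is acylated and the allylic alcohol stays free.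

Step 4
Reactants: 2 1-[2-hydroxy-6-methoxy-4-(methoxymethoxy)phenyl]ethan-1-one; 5 4-[(E)-3-hydroxyprop-1-en-1-yl]phenyl pivalate
Product: 6 4-[(E)-3-[2-acetyl-3-methoxy-5-(methoxymethoxy)phenoxy]prop-1-en-1-yl]phenyl pivalate
Conditions: PPh3 (1.3 equiv), DIAD (1.3 equiv), THF, 0 °C to rt
Reagents that add atoms: none
Why: Mitsunobu etherification works because the chelated phenol is acidic enough to protonate the betaine and then displaces the primary alkoxyphosphonium group by SN2, leaving the E-olefin unchanged.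

Step 5
Reactants: 6 4-[(E)-3-[2-acetyl-3-methoxy-5-(methoxymethoxy)phenoxy]prop-1-en-1-yl]phenyl pivalate
Product: 8 4-[(1S)-1-[3-acetyl-2-hydroxy-4-methoxy-6-(methoxymethoxy)phenyl]prop-2-en-1-yl]phenyl pivalate, via ortho-dienone 7 (not isolated)
Conditions: [Cu(t-Bu-box)](SbF6)2 (10 mol %, the enantiomer that delivers 8; t-Bu-box = 2,2'-(propane-2,2-diyl)bis(4-tert-butyl-4,5-dihydrooxazole)), 4 Å MS, ClCH2CH2Cl, 40 °C
Reagents that add atoms: none
Why: Proposed new method: a catalytic enantioselective aromatic Claisen rearrangement of a benzenoid 2-acylaryl cinnamyl ether, in which the cationic divalent copper centre binds the ketone oxygen and the ether oxygen of 6 in a six-membered chelate, which polarises the O–CH2 bond (charge-accelerated [3,3] shift at 40 °C instead of about 180 °C) and lets the C2-symmetric ligand block one face of the chelate plane, so that the (E)-cinnamyl group folds over the open face onto C-3' (the only free ortho carbon, activated by its ortho and para oxygens) through a chair transition state and sets the bis-benzylic centre as (S) before dienone 7 tautomerises to the hydrogen-bonded phenol 8, while the electron-poor pivalate disfavours ionisation to a cinnamyl cation that would erode ee; the closest known reaction types are chiral Lewis acid catalysed aromatic Claisen rearrangements of allyl 2-naphthyl ethers carrying a chelating carbonyl group and the bis(oxazoline)–copper catalysed Claisen rearrangement of 2-alkoxycarbonyl allyl vinyl ethers by two-point binding.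

Step 6
Reactants: 9 3-phenylpropanal
Product: 11 (3S)-1-phenylhex-5-en-3-ol, via borinate ester 10 (not isolated)
Conditions: (+)-Ipc2BOMe (from (−)-α-pinene), CH2=CHCH2MgBr, Et2O, 0 °C to rt; then 9, −78 °C; then 3 M NaOH, 30% H2O2, rt
Reagents that add atoms: allylmagnesium bromide, C=CC[Mg]Br; (+)-B-methoxydiisopinocampheylborane, COB([C@H]1C[C@H]2C[C@@H]([C@@H]1C)C2(C)C)[C@H]1C[C@H]2C[C@@H]([C@@H]1C)C2(C)C (its boron and isopinocampheyl groups are held in 10 only)
Why: Brown asymmetric allylboration through a closed six-membered chair transition state delivers the allyl group of the (−)-α-pinene-derived reagent to the Re face of the aldehyde, setting the (S)-carbinol (typically above 90% ee), and oxidative work-up frees the alcohol.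

Step 7
Reactants: 8 4-[(1S)-1-[3-acetyl-2-hydroxy-4-methoxy-6-(methoxymethoxy)phenyl]prop-2-en-1-yl]phenyl pivalate; 11 (3S)-1-phenylhex-5-en-3-ol (3 equiv)
Product: 12 4-[(1S,2E,5S)-1-[3-acetyl-2-hydroxy-4-methoxy-6-(methoxymethoxy)phenyl]-5-hydroxy-7-phenylhept-2-en-1-yl]phenyl pivalate
Conditions: second-generation Hoveyda–Grubbs catalyst RuCl2(H2IMes)(=CH-C6H4-2-O-i-Pr) (5 mol %), 1,4-benzoquinone (10 mol %), CH2Cl2, 40 °C
Reagents that add atoms: none
Why: Olefin cross-metathesis is selective because the hindered 3,3-diarylpropene does not homodimerise while the excess homoallylic alcohol dimerises reversibly, the bulky allylic substituent enforces the E-olefin, benzoquinone suppresses Ru–H olefin migration into the bis-benzylic position, and neither stereocentre is touched.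

Step 8
Reactants: 12 4-[(1S,2E,5S)-1-[3-acetyl-2-hydroxy-4-methoxy-6-(methoxymethoxy)phenyl]-5-hydroxy-7-phenylhept-2-en-1-yl]phenyl pivalate; 13 4-(methoxymethoxy)benzaldehyde (2 equiv)
Product: 16 (E)-1-[2-hydroxy-3-[(1S,2E,5S)-5-hydroxy-1-(4-hydroxyphenyl)-7-phenylhept-2-en-1-yl]-6-methoxy-4-(methoxymethoxy)phenyl]-3-[4-(methoxymethoxy)phenyl]prop-2-en-1-one, via phenol ketone 14 (not isolated), via aldol adduct 15 (not isolated)
Conditions: KOH (50% aq., 20 equiv), EtOH, argon, 0 °C to rt, 36 h; then 1 M HCl to pH 5 at 0 °C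
Reagents that add atoms: none
Why: Claisen–Schmidt condensation (aldol addition then E1cB dehydration) gives the E-enone after the pivalate is saponified in the same pot, and the bis-benzylic C–H flanked by two phenoxide rings is too weakly acidic to epimerise or let the olefin migrate.

Step 9
Reactants: 16 (E)-1-[2-hydroxy-3-[(1S,2E,5S)-5-hydroxy-1-(4-hydroxyphenyl)-7-phenylhept-2-en-1-yl]-6-methoxy-4-(methoxymethoxy)phenyl]-3-[4-(methoxymethoxy)phenyl]prop-2-en-1-one
Product: 17 calyxin H, (E)-1-[2,4-dihydroxy-3-[(1S,2E,5S)-5-hydroxy-1-(4-hydroxyphenyl)-7-phenylhept-2-en-1-yl]-6-methoxyphenyl]-3-(4-hydroxyphenyl)prop-2-en-1-one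
Conditions: HCl (1.25 M in MeOH), 25–35 °C, stopped at full conversion
Reagents that add atoms: none
Why: Acid-catalysed acetal exchange (MOM cleavage by methanolysis) frees both phenols under conditions mild enough to leave the 2'-hydroxychalcone uncyclised and the stereocentres, which have no ionisable group, untouched.

**Compound list**

1 | 2',4'-dihydroxy-6'-methoxyacetophenone | CC(=O)c1c(O)cc(O)cc1OC | starting material
2 | 1-[2-hydroxy-6-methoxy-4-(methoxymethoxy)phenyl]ethan-1-one | CC(=O)c1c(O)cc(OCOC)cc1OC | intermediate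
3 | methyl (E)-3-(4-hydroxyphenyl)prop-2-enoate | COC(=O)/C=C/c1ccc(O)cc1 | starting material
4 | 4-[(E)-3-hydroxyprop-1-en-1-yl]phenol | OC/C=C/c1ccc(O)cc1 | intermediate
5 | 4-[(E)-3-hydroxyprop-1-en-1-yl]phenyl pivalate | CC(C)(C)C(=O)Oc1ccc(/C=C/CO)cc1 | intermediate
6 | 4-[(E)-3-[2-acetyl-3-methoxy-5-(methoxymethoxy)phenoxy]prop-1-en-1-yl]phenyl pivalate | CC(=O)c1c(OC/C=C/c2ccc(OC(=O)C(C)(C)C)cc2)cc(OCOC)cc1OC | intermediate
7 | 4-[(1R)-1-[(1R)-3-acetyl-4-methoxy-6-(methoxymethoxy)-2-oxocyclohexa-3,5-dien-1-yl]prop-2-en-1-yl]phenyl pivalate (ortho-dienone) | CC(=O)C1=C(OC)C=C(OCOC)[C@@H]([C@@H](C=C)c2ccc(OC(=O)C(C)(C)C)cc2)C1=O | intermediate (not isolated)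
8 | 4-[(1S)-1-[3-acetyl-2-hydroxy-4-methoxy-6-(methoxymethoxy)phenyl]prop-2-en-1-yl]phenyl pivalate | CC(=O)c1c(O)c([C@@H](C=C)c2ccc(OC(=O)C(C)(C)C)cc2)c(OCOC)cc1OC | intermediate
9 | 3-phenylpropanal | O=CCCc1ccccc1 | starting material
10 | (3S)-1-phenylhex-5-en-3-yl diisopinocampheylborinate (isopinocampheyl groups from (−)-α-pinene) | C=CC[C@@H](OB([C@H]1C[C@H]2C[C@@H]([C@@H]1C)C2(C)C)[C@H]1C[C@H]2C[C@@H]([C@@H]1C)C2(C)C)CCc1ccccc1 | intermediate (not isolated)
11 | (3S)-1-phenylhex-5-en-3-ol | C=CC[C@@H](O)CCc1ccccc1 | intermediate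
12 | 4-[(1S,2E,5S)-1-[3-acetyl-2-hydroxy-4-methoxy-6-(methoxymethoxy)phenyl]-5-hydroxy-7-phenylhept-2-en-1-yl]phenyl pivalate | CC(=O)c1c(O)c([C@@H](/C=C/C[C@@H](O)CCc2ccccc2)c2ccc(OC(=O)C(C)(C)C)cc2)c(OCOC)cc1OC | intermediate
13 | 4-(methoxymethoxy)benzaldehyde | COCOc1ccc(C=O)cc1 | starting material
14 | 1-[2-hydroxy-3-[(1S,2E,5S)-5-hydroxy-1-(4-hydroxyphenyl)-7-phenylhept-2-en-1-yl]-6-methoxy-4-(methoxymethoxy)phenyl]ethan-1-one | CC(=O)c1c(O)c([C@@H](/C=C/C[C@@H](O)CCc2ccccc2)c2ccc(O)cc2)c(OCOC)cc1OC | intermediate (not isolated)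
15 | 3-hydroxy-1-[2-hydroxy-3-[(1S,2E,5S)-5-hydroxy-1-(4-hydroxyphenyl)-7-phenylhept-2-en-1-yl]-6-methoxy-4-(methoxymethoxy)phenyl]-3-[4-(methoxymethoxy)phenyl]propan-1-one (both epimers at the new carbinol) | COCOc1ccc(C(O)CC(=O)c2c(O)c([C@@H](/C=C/C[C@@H](O)CCc3ccccc3)c3ccc(O)cc3)c(OCOC)cc2OC)cc1 | intermediate (not isolated)
16 | (E)-1-[2-hydroxy-3-[(1S,2E,5S)-5-hydroxy-1-(4-hydroxyphenyl)-7-phenylhept-2-en-1-yl]-6-methoxy-4-(methoxymethoxy)phenyl]-3-[4-(methoxymethoxy)phenyl]prop-2-en-1-one | COCOc1ccc(/C=C/C(=O)c2c(O)c([C@@H](/C=C/C[C@@H](O)CCc3ccccc3)c3ccc(O)cc3)c(OCOC)cc2OC)cc1 | intermediate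
17 | calyxin H | COc1cc(O)c([C@@H](/C=C/C[C@@H](O)CCc2ccccc2)c2ccc(O)cc2)c(O)c1C(=O)/C=C/c1ccc(O)cc1 | target

**Step count and risks**

Total: 9 steps. Longest linear sequence: 7 steps (3 → 4 → 5 → 6 → 8 → 12 → 16 → 17, steps 2, 3, 4, 5, 7, 8, 9).

The three steps most likely to fail are steps 5, 8 and 9.

Step 5 (the proposed new rearrangement) may fail in two ways: the 2-hydroxyaryl ketone product may hold the copper and stop turnover, or the ether may ionise and give [1,3] or para products with low ee. The fallback uses known chemistry only, sets out from 6 and comes back at 8. Compound 6 is heated in N,N-diethylaniline at 180 °C, a classical thermal aromatic Claisen rearrangement to the only free ortho carbon. This gives racemic 4-[1-[3-acetyl-2-hydroxy-4-methoxy-6-(methoxymethoxy)phenyl]prop-2-en-1-yl]phenyl pivalate F1. F1 is resolved by preparative chiral SFC (amylose tris(3,5-dimethylphenylcarbamate) phase, CO2/MeOH) into 8 and the (1R)-enantiomer F2, which is set aside.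

Step 8 exposes the molecule to concentrated KOH for many hours; the risks are incomplete condensation, base-induced olefin migration that would destroy the bis-benzylic centre, and flavanone formation on work-up. The fallback sets out from 12 and comes back at 16, replacing the thermodynamic condensation by a directed aldol. Compound 12 is treated with LiN(SiMe3)2 (3.3 equiv) in THF at −78 °C to give the phenoxide–alkoxide–kinetic enolate, then 13 is added and the mixture is quenched cold with AcOH. This gives 4-[(1S,2E,5S)-5-hydroxy-1-[2-hydroxy-3-[3-hydroxy-3-[4-(methoxymethoxy)phenyl]propanoyl]-4-methoxy-6-(methoxymethoxy)phenyl]-7-phenylhept-2-en-1-yl]phenyl pivalate F3. Brief treatment of F3 with K2CO3 in MeOH at rt causes E1cB dehydration and methanolysis of the pivalate to give 16.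

Step 9 applies acid to the finished 2'-hydroxy-6'-methoxychalcone, which can close to the flavanone, and to the electron-rich allylic system. The fallback sets out from 12 and comes back at 17, moving the acid step ahead of the enone and ending under neutral conditions. Compound 12 is treated with HCl in MeOH at 40 °C, which is harmless at the acetophenone stage, to give 4-[(1S,2E,5S)-1-(3-acetyl-2,6-dihydroxy-4-methoxyphenyl)-5-hydroxy-7-phenylhept-2-en-1-yl]phenyl pivalate F4. Claisen–Schmidt condensation of F4 with 4-(allyloxy)benzaldehyde F5 (KOH, EtOH, rt; the pivalate is lost in the same pot) gives (E)-3-[4-(allyloxy)phenyl]-1-[2,4-dihydroxy-3-[(1S,2E,5S)-5-hydroxy-1-(4-hydroxyphenyl)-7-phenylhept-2-en-1-yl]-6-methoxyphenyl]prop-2-en-1-one F6. The aryl allyl ether of F6 is cleaved with Pd(PPh3)4 (5 mol %, zerovalent palladium) and morpholine in THF at rt to give 17.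

**Further compounds**

F1 | step 5 | racemic 4-[1-[3-acetyl-2-hydroxy-4-methoxy-6-(methoxymethoxy)phenyl]prop-2-en-1-yl]phenyl pivalate | CC(=O)c1c(O)c(C(C=C)c2ccc(OC(=O)C(C)(C)C)cc2)c(OCOC)cc1OC
F2 | step 5 | 4-[(1R)-1-[3-acetyl-2-hydroxy-4-methoxy-6-(methoxymethoxy)phenyl]prop-2-en-1-yl]phenyl pivalate | CC(=O)c1c(O)c([C@H](C=C)c2ccc(OC(=O)C(C)(C)C)cc2)c(OCOC)cc1OC
F3 | step 8 | 4-[(1S,2E,5S)-5-hydroxy-1-[2-hydroxy-3-[3-hydroxy-3-[4-(methoxymethoxy)phenyl]propanoyl]-4-methoxy-6-(methoxymethoxy)phenyl]-7-phenylhept-2-en-1-yl]phenyl pivalate (both carbinol epimers) | COCOc1ccc(C(O)CC(=O)c2c(O)c([C@@H](/C=C/C[C@@H](O)CCc3ccccc3)c3ccc(OC(=O)C(C)(C)C)cc3)c(OCOC)cc2OC)cc1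
F4 | step 9 | 4-[(1S,2E,5S)-1-(3-acetyl-2,6-dihydroxy-4-methoxyphenyl)-5-hydroxy-7-phenylhept-2-en-1-yl]phenyl pivalate | CC(=O)c1c(O)c([C@@H](/C=C/C[C@@H](O)CCc2ccccc2)c2ccc(OC(=O)C(C)(C)C)cc2)c(O)cc1OC
F5 | step 9 | 4-(allyloxy)benzaldehyde (bought) | C=CCOc1ccc(C=O)cc1
F6 | step 9 | (E)-3-[4-(allyloxy)phenyl]-1-[2,4-dihydroxy-3-[(1S,2E,5S)-5-hydroxy-1-(4-hydroxyphenyl)-7-phenylhept-2-en-1-yl]-6-methoxyphenyl]prop-2-en-1-one | C=CCOc1ccc(/C=C/C(=O)c2c(O)c([C@@H](/C=C/C[C@@H](O)CCc3ccccc3)c3ccc(O)cc3)c(O)cc2OC)cc1
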